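## Retrosynthetic overview

1. Target 30 ⇐ desilylation of 29 ⇐ Stille union of the (E)-vinylstannane made from alkyne 19 with bromodienamide 27.
2. 19 ⇐ N-acylation (acid 15) of the 2-amino enone released from 2-azido enone 11.
3. 11 ⇐ enantiotopic-group-selective azidolysis, then dehydration, of meso bis-epoxy ketone 7: one oxirane becomes the C=C–N unit, the other stays as the oxirane of the target.
4. 7 ⇐ double nucleophilic epoxidation of silyl quinol 5 (both oxiranes closed in one operation, trans to OSiEt3) ⇐ quinone monoketal 1 + ethynylmagnesium bromide 2.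
5. Ring order: carbocycle (bought as 1) → both oxiranes together (step 2) → one oxirane opened (steps 3, 4); the cyclopentenone ring comes in ready-made from cyclopentane-1,3-dione 20.

Assumption: the target SMILES is read literally, i.e. tertiary OH trans to the oxirane oxygen, (1R,5S,6S) in 7-oxabicyclo[4.1.0]hept-3-en-2-one numbering; 1, 12 and 23 are taken as catalogue chemicals.

## Route

Step 1
Reactants: 1 4,4-dimethoxycyclohexa-2,5-dien-1-one; 2 ethynylmagnesium bromide
Product: 5 4-ethynyl-4-[(triethylsilyl)oxy]cyclohexa-2,5-dien-1-one, via magnesium alkoxide 3 (not isolated), via silyl ketal 4 (not isolated)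
Conditions: HC≡CMgBr (1.2 equiv), THF, −78 to 0 °C; Et3SiOTf (1.4 equiv), −78 to 0 °C; then 5% aq. oxalic acid, THF, rt, 1 h
Reagents that add atoms: triethylsilyl trifluoromethanesulfonate, CC[Si](CC)(CC)OS(=O)(=O)C(F)(F)F; water, O
Why: 1,2-Grignard addition of the alkynyl nucleophile to the ketal-masked quinone carbonyl, trapping of the tertiary magnesium alkoxide by the silyl triflate and mild acid ketal hydrolysis give the prochiral dienone; no stereocentre is formed.

Step 2
Reactants: 5 4-ethynyl-4-[(triethylsilyl)oxy]cyclohexa-2,5-dien-1-one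
Product: 7 meso-(1R,3S,5R,6r,7S)-6-ethynyl-6-[(triethylsilyl)oxy]-4,8-dioxatricyclo[5.1.0.0(3,5)]octan-2-one, via monoepoxide 6 (not isolated)
Conditions: t-BuOOH (5.5 M in decane, 4 equiv), DBU (2.5 equiv), CH2Cl2, 0 °C to rt
Reagents that add atoms: tert-butyl hydroperoxide, CC(C)(C)OO
Why: Double Weitz–Scheffer nucleophilic epoxidation: with a metal-free counter-ion (no alkoxide-directed delivery) each t-BuOO− should add to the β-carbon anti to the bulky, non-chelating C–OSiEt3 group (Felkin–Anh sense; the slim ethynyl offers no hindrance), so both oxiranes close on the ethynyl face and one meso bis-epoxide results, fixing the relative configuration of the three future stereocentres in a single operation.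

Step 3
Reactants: 7 meso bis-epoxy ketone
Product: 9 (1R,3R,4R,5S,6S)-3-azido-5-ethynyl-4-hydroxy-5-[(triethylsilyl)oxy]-7-oxabicyclo[4.1.0]heptan-2-one, via trimethylsilyl ether 8 (not isolated)
Conditions: (R,R)-(salen)CrN3 (5 mol%; salen = N,N'-bis(3,5-di-tert-butylsalicylidene)cyclohexane-1,2-diaminato), Me3SiN3 (1.1 equiv), t-BuOMe, 0 °C to rt; then citric acid, MeOH, 0 °C
Reagents that add atoms: azidotrimethylsilane, C[Si](C)(C)N=[N+]=[N-]
Why: Proposed new method: enantiotopic-group-selective azidolysis of a meso bis(α,β-epoxy) ketone, the closest known reaction being the Jacobsen (salen)CrN3/Me3SiN3 desymmetrisation of meso epoxides (one chromium centre activates the oxirane, a second delivers azide); the two oxiranes are mirror images, so a catalyst that distinguishes the two enantiotopic carbons of cyclohexene oxide should likewise pick one α-carbon over its mirror-image partner, regiochemistry (α-carbon, not the neopentyl β-carbon) follows from the carbonyl-accelerated SN2 and the adjacent quaternary centre, anti opening puts azide trans to the new hydroxyl, and the surviving oxirane fixes the absolute configuration; the (R,R) catalyst is chosen by analogy with cyclohexene oxide, the sense must be confirmed on the first run, and the (S,S) catalyst is equally available.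

Step 4
Reactants: 9 azido alcohol
Product: 11 (1R,5R,6S)-3-azido-5-ethynyl-5-[(triethylsilyl)oxy]-7-oxabicyclo[4.1.0]hept-3-en-2-one, via mesylate 10 (not isolated)
Conditions: MsCl (1.5 equiv), Et3N (4 equiv), CH2Cl2, −20 to 0 °C
Reagents that add atoms: none
Why: Mesylation of the β-hydroxyl and E1cB elimination through the acidified α-azido ketone enolate give the 2-azido enone; the azide- and hydroxyl-bearing carbons become sp2 while the quaternary centre and the oxirane are untouched.

Step 5
Reactants: 12 (E)-4-methylpent-2-enal; 13 triethyl 4-phosphonocrotonate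
Product: 15 (2E,4E,6E)-8-methylnona-2,4,6-trienoic acid, via ethyl trienoate 14 (not isolated)
Conditions: LiN(SiMe3)2, THF, −78 to 0 °C; then LiOH, MeOH/H2O, 40 °C; HCl work-up; recrystallise
Reagents that add atoms: lithium hydroxide, [Li+].[OH-]
Why: Vinylogous Horner–Wadsworth–Emmons olefination forms the new C4=C5 bond with E selectivity (the other two alkenes are already E), and saponification in the same pot plus recrystallisation gives the all-E acid.

Step 6
Reactants: 11 azido enone; 15 trienoic acid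
Product: 19 (2E,4E,6E)-N-[(1R,5R,6S)-5-ethynyl-2-oxo-5-[(triethylsilyl)oxy]-7-oxabicyclo[4.1.0]hept-3-en-3-yl]-8-methylnona-2,4,6-trienamide, via trienoyl chloride 16 (not isolated), via iminophosphorane 17 (not isolated), via aminoenone 18 (not isolated)
Conditions: 15, (COCl)2, cat. DMF, CH2Cl2, 0 °C to rt, evaporate; 11, PMe3 (1.05 equiv), THF, 0 °C, then H2O, rt, evaporate; combine, pyridine, CH2Cl2, −20 to 0 °C, dark
Reagents that add atoms: none
Why: Staudinger reduction (iminophosphorane hydrolysis) frees the 2-amino enone under neutral conditions that spare oxirane, enone and alkyne, and the unstable enamine is N-acylated at once by the acid chloride (amide formation); no stereocentre is touched.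

Step 7
Reactants: 20 cyclopentane-1,3-dione
Product: 21 2-nitrocyclopentane-1,3-dione (enol form)
Conditions: fuming HNO3, Et2O, 0 °C
Reagents that add atoms: nitric acid, O[N+](=O)[O-]
Why: Electrophilic nitration at the doubly activated C2 of the enolised 1,3-dione.

Step 8
Reactants: 21 2-nitrocyclopentane-1,3-dione
Product: 22 2-amino-3-hydroxycyclopent-2-en-1-one hydrochloride
Conditions: H2 (1 atm), 10% Pd/C, HCl, MeOH, rt
Reagents that add atoms: hydrogen chloride, Cl
Why: Catalytic hydrogenation of the nitro group; the amine is trapped as its hydrochloride, which prevents self-condensation.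

Step 9
Reactants: 23 glutaconaldehyde potassium salt
Product: 24 (2E,4E)-5-bromopenta-2,4-dienal
Conditions: PPh3, Br2, CH2Cl2, −20 °C to rt; cat. TsOH to equilibrate to 2E,4E
Reagents that add atoms: bromine, BrBr
Why: The dienolate oxygen is activated as an oxyphosphonium salt and displaced by bromide (Appel-type deoxybromination by addition–elimination), and the product equilibrates to the (2E,4E) isomer.

Step 10
Reactants: 24 (2E,4E)-5-bromopenta-2,4-dienal
Product: 25 (2E,4E)-5-bromopenta-2,4-dienoic acid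
Conditions: NaClO2, NaH2PO4, 2-methylbut-2-ene, t-BuOH/H2O, 0 °C to rt
Reagents that add atoms: sodium chlorite, [Na+].[O-]Cl=O
Why: Pinnick oxidation converts the enal to the acid without touching the vinyl bromide or the alkene geometry.

Step 11
Reactants: 25 (2E,4E)-5-bromopenta-2,4-dienoic acid; 22 2-amino-3-hydroxycyclopent-2-en-1-one hydrochloride
Product: 27 (2E,4E)-5-bromo-N-(2-hydroxy-5-oxocyclopent-1-en-1-yl)penta-2,4-dienamide, via bromodienoyl chloride 26 (not isolated)
Conditions: (COCl)2, cat. DMF, CH2Cl2, 0 °C to rt, evaporate; then 22, Et3N (3 equiv), DMF, 0 °C to rt; acidic work-up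
Reagents that add atoms: none
Why: Acid chloride formation and N-acylation of the amine (any O-acyl enol ester passes its acyl group on to nitrogen) give the amide of the vinylogous acid.

Step 12
Reactants: 19 enamide alkyne; 27 bromodienamide
Product: 29 (2E,4E,6E)-N-[(1R,5S,6S)-5-[(1E,3E,5E)-7-[(2-hydroxy-5-oxocyclopent-1-en-1-yl)amino]-7-oxohepta-1,3,5-trien-1-yl]-2-oxo-5-[(triethylsilyl)oxy]-7-oxabicyclo[4.1.0]hept-3-en-3-yl]-8-methylnona-2,4,6-trienamide, via vinylstannane 28 (not isolated)
Conditions: Pd(PPh3)2Cl2 (3 mol%), Bu3SnH (1.2 equiv, slow addition), THF, 0 °C, 20 min; then 27 (1.2 equiv), PdCl2(MeCN)2 (5 mol%), DMF, rt, dark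
Reagents that add atoms: none
Why: Palladium-catalysed syn hydrostannation puts tin on the terminal carbon ((E)-β-stannane, the fully substituted propargylic carbon blocks the internal position) and a Stille coupling in the same flask joins it to the (E)-vinyl bromide with retention of both alkene geometries.

Step 13
Reactants: 29 silyl-protected target
Product: 30 (2E,4E,6E)-N-[(1R,5S,6S)-5-hydroxy-5-[(1E,3E,5E)-7-[(2-hydroxy-5-oxocyclopent-1-en-1-yl)amino]-7-oxohepta-1,3,5-trien-1-yl]-2-oxo-7-oxabicyclo[4.1.0]hept-3-en-3-yl]-8-methylnona-2,4,6-trienamide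
Conditions: HF·pyridine, pyridine, THF, 0 °C to rt, dark
Reagents that add atoms: none
Why: Fluoride-mediated silyl ether cleavage under buffered acidic conditions, which avoid the base-induced Payne rearrangement of the trans-epoxy alcohol and leave oxirane and polyenes intact.

## Compound list

1 | 4,4-dimethoxycyclohexa-2,5-dien-1-one | COC1(OC)C=CC(=O)C=C1 | starting material
2 | ethynylmagnesium bromide | C#C[Mg]Br | starting material
3 | bromomagnesium 1-ethynyl-4,4-dimethoxycyclohexa-2,5-dien-1-olate | C#CC1(O[Mg]Br)C=CC(OC)(OC)C=C1 | intermediate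
4 | triethyl[(1-ethynyl-4,4-dimethoxycyclohexa-2,5-dien-1-yl)oxy]silane | C#CC1(O[Si](CC)(CC)CC)C=CC(OC)(OC)C=C1 | intermediate
5 | 4-ethynyl-4-[(triethylsilyl)oxy]cyclohexa-2,5-dien-1-one | C#CC1(O[Si](CC)(CC)CC)C=CC(=O)C=C1 | intermediate
6 | rac-(1R*,5R*,6S*)-5-ethynyl-5-[(triethylsilyl)oxy]-7-oxabicyclo[4.1.0]hept-3-en-2-one (oxirane cis to ethynyl; racemate, one enantiomer drawn) | O=C1C=C[C@@](O[Si](CC)(CC)CC)(C#C)[C@H]2O[C@H]21 | intermediate
7 | meso-(1R,3S,5R,6r,7S)-6-ethynyl-6-[(triethylsilyl)oxy]-4,8-dioxatricyclo[5.1.0.0(3,5)]octan-2-one (both oxirane oxygens cis to ethynyl, trans to OSiEt3) | O=C1[C@H]2O[C@H]2[C@@](O[Si](CC)(CC)CC)(C#C)[C@H]3O[C@H]31 | intermediate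
8 | 4-O-trimethylsilyl ether of 9 (same configuration) | [N-]=[N+]=N[C@@H]1[C@@H](O[Si](C)(C)C)[C@@](O[Si](CC)(CC)CC)(C#C)[C@H]2O[C@H]2C1=O | intermediate
9 | (1R,3R,4R,5S,6S)-3-azido-5-ethynyl-4-hydroxy-5-[(triethylsilyl)oxy]-7-oxabicyclo[4.1.0]heptan-2-one (azide trans to 4-OH; 4-OH, oxirane and ethynyl on one face) | [N-]=[N+]=N[C@@H]1[C@@H](O)[C@@](O[Si](CC)(CC)CC)(C#C)[C@H]2O[C@H]2C1=O | intermediate
10 | 4-O-methanesulfonate of 9 (same configuration) | [N-]=[N+]=N[C@@H]1[C@@H](OS(C)(=O)=O)[C@@](O[Si](CC)(CC)CC)(C#C)[C@H]2O[C@H]2C1=O | intermediate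
11 | (1R,5R,6S)-3-azido-5-ethynyl-5-[(triethylsilyl)oxy]-7-oxabicyclo[4.1.0]hept-3-en-2-one | [N-]=[N+]=NC1=C[C@@](O[Si](CC)(CC)CC)(C#C)[C@H]2O[C@H]2C1=O | intermediate
12 | (E)-4-methylpent-2-enal | CC(C)/C=C/C=O | starting material
13 | triethyl 4-phosphonocrotonate, ethyl (E)-4-(diethoxyphosphoryl)but-2-enoate | CCOC(=O)/C=C/CP(=O)(OCC)OCC | starting material
14 | ethyl (2E,4E,6E)-8-methylnona-2,4,6-trienoate | CCOC(=O)/C=C/C=C/C=C/C(C)C | intermediate
15 | (2E,4E,6E)-8-methylnona-2,4,6-trienoic acid | CC(C)/C=C/C=C/C=C/C(=O)O | intermediate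
16 | (2E,4E,6E)-8-methylnona-2,4,6-trienoyl chloride | CC(C)/C=C/C=C/C=C/C(Cl)=O | intermediate
17 | (1R,5R,6S)-5-ethynyl-5-[(triethylsilyl)oxy]-3-[(trimethylphosphoranylidene)amino]-7-oxabicyclo[4.1.0]hept-3-en-2-one | CP(C)(C)=NC1=C[C@@](O[Si](CC)(CC)CC)(C#C)[C@H]2O[C@H]2C1=O | intermediate
18 | (1R,5R,6S)-3-amino-5-ethynyl-5-[(triethylsilyl)oxy]-7-oxabicyclo[4.1.0]hept-3-en-2-one | NC1=C[C@@](O[Si](CC)(CC)CC)(C#C)[C@H]2O[C@H]2C1=O | intermediate
19 | (2E,4E,6E)-N-[(1R,5R,6S)-5-ethynyl-2-oxo-5-[(triethylsilyl)oxy]-7-oxabicyclo[4.1.0]hept-3-en-3-yl]-8-methylnona-2,4,6-trienamide | CC(C)/C=C/C=C/C=C/C(=O)NC1=C[C@@](O[Si](CC)(CC)CC)(C#C)[C@H]2O[C@H]2C1=O | intermediate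
20 | cyclopentane-1,3-dione | O=C1CCC(=O)C1 | starting material
21 | 2-nitrocyclopentane-1,3-dione (enol form) | O=C1CCC(O)=C1[N+](=O)[O-] | intermediate
22 | 2-amino-3-hydroxycyclopent-2-en-1-one hydrochloride | Cl.NC1=C(O)CCC1=O | intermediate
23 | glutaconaldehyde potassium salt, potassium (1E,3E)-5-oxopenta-1,3-dien-1-olate | [K+].[O-]/C=C/C=C/C=O | starting material
24 | (2E,4E)-5-bromopenta-2,4-dienal | Br/C=C/C=C/C=O | intermediate
25 | (2E,4E)-5-bromopenta-2,4-dienoic acid | Br/C=C/C=C/C(=O)O | intermediate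
26 | (2E,4E)-5-bromopenta-2,4-dienoyl chloride | Br/C=C/C=C/C(Cl)=O | intermediate
27 | (2E,4E)-5-bromo-N-(2-hydroxy-5-oxocyclopent-1-en-1-yl)penta-2,4-dienamide | Br/C=C/C=C/C(=O)NC1=C(O)CCC1=O | intermediate
28 | (2E,4E,6E)-8-methyl-N-[(1R,5R,6S)-2-oxo-5-[(E)-2-(tributylstannyl)ethenyl]-5-[(triethylsilyl)oxy]-7-oxabicyclo[4.1.0]hept-3-en-3-yl]nona-2,4,6-trienamide | CC(C)/C=C/C=C/C=C/C(=O)NC1=C[C@@](O[Si](CC)(CC)CC)(/C=C/[Sn](CCCC)(CCCC)CCCC)[C@H]2O[C@H]2C1=O | intermediate
29 | (2E,4E,6E)-N-[(1R,5S,6S)-5-[(1E,3E,5E)-7-[(2-hydroxy-5-oxocyclopent-1-en-1-yl)amino]-7-oxohepta-1,3,5-trien-1-yl]-2-oxo-5-[(triethylsilyl)oxy]-7-oxabicyclo[4.1.0]hept-3-en-3-yl]-8-methylnona-2,4,6-trienamide | CC(C)/C=C/C=C/C=C/C(=O)NC1=C[C@@](O[Si](CC)(CC)CC)(/C=C/C=C/C=C/C(=O)NC2=C(O)CCC2=O)[C@H]2O[C@H]2C1=O | intermediate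
30 | (2E,4E,6E)-N-[(1R,5S,6S)-5-hydroxy-5-[(1E,3E,5E)-7-[(2-hydroxy-5-oxocyclopent-1-en-1-yl)amino]-7-oxohepta-1,3,5-trien-1-yl]-2-oxo-7-oxabicyclo[4.1.0]hept-3-en-3-yl]-8-methylnona-2,4,6-trienamide (CNP0215439.3) | CC(C)/C=C/C=C/C=C/C(=O)NC1=C[C@@](O)(/C=C/C=C/C=C/C(=O)NC2=C(O)CCC2=O)[C@H]2O[C@H]2C1=O | target

## Step count and risks

Total step count: 13. Longest linear sequence: 7 steps (1, 2, 3, 4, 6, 12, 13, from compound 1).

The three steps most likely to fail:

1. The double epoxidation (step 2). The face selectivity is a prediction: if t-BuOO− adds syn to the C–O bond instead, the oxiranes end cis to the oxygen and the wrong C4 relative configuration is carried forward. The fallback sets out from 5 and comes back at 7, replacing nucleophilic epoxidation by hydroxyl-directed epoxidation. Luche reduction of 5 (NaBH4, CeCl3·7H2O, MeOH, −78 °C; hydride enters on the face of the C4 oxygen) gives cis-4-ethynyl-4-[(triethylsilyl)oxy]cyclohexa-2,5-dien-1-ol F1, with the new hydroxyl cis to ethynyl. VO(acac)2/t-BuOOH then delivers both oxygens syn to that allylic hydroxyl, again two oxiranes at once, to give the all-cis bis-epoxy alcohol F2. Dess–Martin periodinane oxidises F2 to 7. This costs two extra steps.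

2. The desymmetrising azidolysis (step 3). No such enantiotopic-oxirane selection on a bis-epoxy ketone is known, so enantioselectivity, sense and rate are all open. The fallback sets out from 7 and comes back at 11, replacing catalysis by a classical resolution in which the resolving group is also the leaving group. Achiral azidolysis (NaN3, CeCl3·7H2O, MeCN/H2O) gives racemic azido alcohol, that is 9 together with its enantiomer, the (1S,3S,4S,5R,6R)-azido alcohol F3. Esterification with (S)-O-methylmandelic acid (EDC·HCl, cat. DMAP, CH2Cl2, 0 °C) gives the (S)-O-methylmandelate of 9 F4 and the (S)-O-methylmandelate of the enantiomer F5, which are separated by chromatography. Treating F4 with Et3N eliminates the mandelate (E1cB) and gives 11. The maximum yield is 50%.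

3. The Staudinger reduction and acylation (step 6). The free 2-amino enone 18 may self-condense or hydrolyse before it is acylated, and it is a weak nucleophile. The fallback sets out from 11 and comes back at 19 without ever freeing the amine. Acid chloride 16 is converted with NaSH (THF/H2O, 0 °C) into (2E,4E,6E)-8-methylnona-2,4,6-trienethioic S-acid F6. F6 reacts with the electron-poor vinyl azide 11 (2,6-lutidine, MeOH, rt) in a thioacid–azide amidation, with loss of dinitrogen and sulfur, to give 19 directly.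

Further compounds
F1 | step 2 | cis-4-ethynyl-4-[(triethylsilyl)oxy]cyclohexa-2,5-dien-1-ol (1-OH cis to ethynyl) | O[C@H]1C=C[C@@](O[Si](CC)(CC)CC)(C#C)C=C1
F2 | step 2 | 6-ethynyl-6-[(triethylsilyl)oxy]-4,8-dioxatricyclo[5.1.0.0(3,5)]octan-2-ol with 2-OH, both oxirane oxygens and ethynyl on one face | O[C@H]1[C@H]2O[C@H]2[C@@](O[Si](CC)(CC)CC)(C#C)[C@H]3O[C@H]31
F3 | step 3 | (1S,3S,4S,5R,6R)-3-azido-5-ethynyl-4-hydroxy-5-[(triethylsilyl)oxy]-7-oxabicyclo[4.1.0]heptan-2-one (enantiomer of 9) | [N-]=[N+]=N[C@H]1[C@H](O)[C@](O[Si](CC)(CC)CC)(C#C)[C@@H]2O[C@@H]2C1=O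
F4 | step 3 | (S)-2-methoxy-2-phenylacetate (4-O-ester) of 9 | [N-]=[N+]=N[C@@H]1[C@@H](OC(=O)[C@@H](OC)c2ccccc2)[C@@](O[Si](CC)(CC)CC)(C#C)[C@H]3O[C@H]3C1=O
F5 | step 3 | (S)-2-methoxy-2-phenylacetate (4-O-ester) of F3 | [N-]=[N+]=N[C@H]1[C@H](OC(=O)[C@@H](OC)c2ccccc2)[C@](O[Si](CC)(CC)CC)(C#C)[C@@H]3O[C@@H]3C1=O
F6 | step 6 | (2E,4E,6E)-8-methylnona-2,4,6-trienethioic S-acid | CC(C)/C=C/C=C/C=C/C(=O)S
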